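## Structural features

The target 19 is a flavonol: a 4H-chromen-4-one in which benzo ring A is fused to pyranone ring C, with aryl ring B attached to C2 through the C2–C1' bond and a hydroxyl group on C3. Ring A carries a hydroxyl on C5 and methyl ethers on C7 and C8, so the ring oxygen O1 (on C8a) stands next to the C8 methoxy carbon. Ring B is a 1,2,4,5-tetrasubstituted benzene with hydroxyls on C2' and C4' and a methyl ether on C5'. There is no stereocentre and every skeletal carbon is sp2, so any stereocentre that appears on the way is temporary and needs no control. The fragile part is the free polyphenol: the hydroxyquinol-type ring B and the 3-hydroxy-4-pyranone enol are easily oxidised in air, above all under base, so they stay masked until the last step. The real difficulty is telling seven oxygens apart (three permanent methyl ethers against four free hydroxyls), fixing the ring A pattern without ambiguity, and bringing in the C3 oxygen. The key step uses the fact that C3 and C4 are neighbours in ring C and both carry oxygen. In the 3,4-dione tautomer both are carbonyl carbons, so the C3–C4 bond is a pinacol retron whose two carbonyls are already tethered through C4a, C8a, O1 and C2.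

## Logic of the disconnections

**19 to 18.** The three O–CH2Ph bonds on O5, O2' and O4' are cut. Benzyl separates these three oxygens from the three permanent methyl ethers, and all three fall in one neutral operation. Every earlier intermediate is then a robust, non-acidic ether. The forward step must spare the C2=C3 bond and the C4 carbonyl, which calls for hydrogenolysis at low pressure and room temperature.

**18 to 16 through 17.** No skeletal bond is cut. C3 and C4 are taken from the carbonyl/enol level down to the carbinol level and C2 returns to sp3. This exposes a vicinal diol, and the C3 oxygen no longer needs a separate hydroxylation. The forward step must oxidise both carbinols without cleaving the C3–C4 bond. Enolisation of 17 towards C2 then follows on its own, because C2–H is alpha to the C3 ketone and the product is the aromatic pyranone.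

**16 to 15.** The C3–C4 bond is cut and ring C opens. Both carbons become aldehyde carbons, joined only through the O1–C2 ether link, so rings A and B are separated apart from one chain. The forward step must couple intramolecularly, start at the aryl aldehyde, and not expel the aryloxide from C2. The benzyl and methyl ethers of 15 are kept because they are inert to SmI2 and leave the end-game at two steps. The design changes lie in how 15 is reached and handled.

**15 to 14 to 13.** No skeletal bond is cut. The two aldehydes are traced to two primary alcohols, and these to an ester (C3) and the aryl aldehyde (C4). The sensitive alpha-aryl-alpha-aryloxy aldehyde then exists for one step only. The oxidation must be free of amine base, because C2–H of 15 is acidic and the ortho formyl group is placed for a five-membered aldol closure.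

**13 to 7 and 12.** The O1–C2 bond is cut, which is the only link between the ring A fragment and the ring B/C2/C3 fragment, so the plan becomes convergent. The phenol of 7 is hindered and hydrogen-bonded, and 13 has the same acidic C2–H next to an ortho formyl group. A redox condensation with the benzylic alcohol 12 under neutral conditions is therefore preferred to carbonate-mediated alkylation with an alpha-bromo ester.

**7 back to 1.** The C4–C4a bond (formyl group) is cut first, then the O5–benzyl bond, then the aryl C–O bond that arises from the formyl carbon of 1. In 6 only one position ortho to the free hydroxyl is open, so magnesium-directed formylation has a single site. Compound 1 already has both methyl ethers and the future O1, and its formyl group sits where O5 is needed. The future O1 must be masked in 2, 4 and 5 by a group that comes off beside a benzyl ether.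

**12 back to 8.** The C1'–C2 bond is cut, then an O–benzyl bond, then the aryl C–O bond from the formyl carbon of 8. The position of 11 that becomes C1' is para to one benzyloxy group and ortho to the other, so it is the most nucleophilic site. Ethyl glyoxylate brings C2 as the carbinol and C3 as the ester in one step. The forward step must stop after one arylation and use a Lewis acid that leaves benzyl ethers alone.

## Other disconnections considered

**Alternative 1:** The cut is the aryl ether bond O1–C8a.
- **Forward key step:** Hydroquinone diketone A2 is oxidised at a carbon anode to acylquinone A3. C8a of A3 is the beta-carbon of a doubly activated enone and takes the enol oxygen of the side-chain diketone (oxa-Michael, 6-endo). Tautomerisation restores the arene and gives A1.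
- **In favour:** Ring C appears with C3 and C4 at their final oxidation level and the C3 oxygen in place as acetate. The aryl C–O bond needs neither halide nor metal, and the anode replaces a stoichiometric oxidant. The hydroquinone should be oxidised well before the benzyl-protected ring B.
- **Against it here:** A1 has a hydroxyl on C8 where a methyl ether is needed. It therefore needs methylation selective for O8 over the chelated O5, then acetate removal and hydrogenolysis, which is three steps after the key step against two. A2 is a 2-acetoxy-1,3-diketone on an unprotected hydroquinone, long to build and prone to acyl migration. A3 is a strong electrophile that can also add electrolyte nucleophiles.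
- **Comparison:** Structurally it uses the para pair O5/O8, whereas the chosen plan uses the vicinal pair at C3/C4. Mechanistically it is two-electron oxidation with polar conjugate addition, against two-electron reduction with radical coupling. On redox economy after ring closure the alternative is the better plan, since no oxidation follows. On the total count it is expected to be equal at best, because ring A must be carried as a hydroquinone acetophenone. The chosen plan has the C8 methyl ether in place from 1.

**Alternative 2:** Three bonds of ring C are cut at once: C4a–C4, C4–C3 and O1–C2. This divides the flavone into iodophenol A5, one carbon from an atmosphere of CO, and arylacetylene A6.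
- **Forward key step:** Zerovalent palladium formed from PdCl2(PPh3)2 inserts into the C–I bond of A5. CO insertion and coupling with A6 give an alkynyl ketone, and amine-mediated 6-endo addition of the phenol gives flavone A4.
- **In favour:** It is the most convergent of the four plans, with three skeletal bonds made in one flask and no redox corrections before the key step. No stereocentre is ever formed, which equals the chosen plan in outcome and is simpler on the way. A5 and A6 could come from 6 and 11. On convergence and on step count (about twelve against fourteen) this alternative is the better one.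
- **Against it here:** A4 lacks the C3 oxygen. It would have to be added afterwards by C3 metalation and oxidation or by epoxidation of the C2=C3 bond, on a substrate with three benzylic ethers. The iodide of A5 sits between a hydroxyl and a benzyloxy group on a very electron-rich ring, so oxidative addition should be slow. Iodination of 6 can also go para, whereas the magnesium-directed formylation of the chosen plan is strictly ortho. 5-Exo closure to the aurone is the usual competitor, and CO is toxic.
- **Comparison:** The alternative is organometallic and polar; the chosen plan is radical. The alternative builds C2=C3 directly but leaves C3 unoxidised. The chosen plan carries both oxygens of C3 and C4 from the start and pays with two redox adjustments.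

**Alternative 3:** Two bonds of ring B are cut, C1'–C2' and C5'–C6', so ring B is built on a finished chromone.
- **Forward key step:** Ethynylchromone A8 acts as a vinylogous ynone whose terminal alkyne carbon is the electrophilic end. It reacts with bis(silyloxy)diene A9: the nucleophilic terminal carbon of A9 bonds to the terminal alkyne carbon, and the ketene acetal carbon bonds to the internal one. Loss of methanol and of the silyl groups aromatises the adduct to A7.
- **In favour:** The 2',4'-dihydroxy-5'-methoxy pattern follows from the polarisation of A9, with both phenols free and no protecting group on ring B. On this point it is better than the chosen plan, which spends three steps on assembling and protecting ring B. The C3 oxygen is present throughout.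
- **Against it here:** A7 has a methyl ether on O5, so a chelation-directed 5-O-demethylation beside three other methyl ethers is added to the end. A8 needs a linear chromone synthesis with functionalisation and alkynylation at C2. A9 is a labile tetra-oxygenated diene. The cycloaddition may divert to open-chain Michael adducts or to the C2=C3 bond.
- **Comparison:** It constructs ring B where the chosen plan constructs ring C, and it is pericyclic or stepwise polar against radical. The linear sequence is expected to be longer than the eleven steps of the chosen plan, which takes both rings from commercial arenes.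

Key step: step 12

Remark: 15 and 16 were checked atom by atom against 19 (O1 next to the C8 methoxy carbon, benzyl on O5, O2' and O4') and need no correction.

Remark: 12 to 17 are racemic or diastereomer mixtures, which is immaterial because 19 is achiral; 8 (O-benzylisovanillin) is taken as a catalogue chemical.

## Route

Step 1
Reactants: 1 3-hydroxy-4,5-dimethoxybenzaldehyde
Product: 2 3,4-dimethoxy-5-(methoxymethoxy)benzaldehyde
Conditions: MOMCl, iPr2NEt, CH2Cl2, 0 °C to rt
Reagents that add atoms: chloromethyl methyl ether (MOMCl), COCCl
Why: O-alkylation of the phenol with the reactive alpha-chloro ether; the MOM acetal masks the oxygen that becomes O1 and withstands peracid, carbonate and benzylation.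

Step 2
Reactants: 2 3,4-dimethoxy-5-(methoxymethoxy)benzaldehyde
Product: 4 3,4-dimethoxy-5-(methoxymethoxy)phenol, via aryl formate 3 (not isolated)
Conditions: mCPBA, CH2Cl2, 0 °C to rt; then K2CO3 (cat.), MeOH, rt
Reagents that add atoms: meta-chloroperoxybenzoic acid (mCPBA), OOC(=O)c1cccc(Cl)c1
Why: Baeyer–Villiger (Dakin-type) oxidation; the para methoxy group makes the aryl group migrate in the Criegee intermediate to give formate 3, which catalytic carbonate in methanol cleaves by transesterification.

Step 3
Reactants: 4 3,4-dimethoxy-5-(methoxymethoxy)phenol
Product: 5 5-(benzyloxy)-1,2-dimethoxy-3-(methoxymethoxy)benzene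
Conditions: BnBr, K2CO3, DMF, rt
Reagents that add atoms: benzyl bromide, BrCc1ccccc1
Why: Williamson ether synthesis on the only free phenol; this places the benzyl group on the oxygen that becomes O5.

Step 4
Reactants: 5 5-(benzyloxy)-1,2-dimethoxy-3-(methoxymethoxy)benzene
Product: 6 5-(benzyloxy)-2,3-dimethoxyphenol
Conditions: HCl (cat.), MeOH, 50 °C
Reagents that add atoms: none
Why: Acid-catalysed acetal exchange removes the MOM group as dimethoxymethane; benzyl and methyl aryl ethers are stable to dilute methanolic acid.

Step 5
Reactants: 6 5-(benzyloxy)-2,3-dimethoxyphenol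
Product: 7 6-(benzyloxy)-2-hydroxy-3,4-dimethoxybenzaldehyde
Conditions: MgCl2, Et3N, (CH2O)n, MeCN, reflux; aq. HCl
Reagents that add atoms: paraformaldehyde (as formaldehyde), C=O
Why: Magnesium-mediated ortho-formylation of a phenol (Casnati–Skattebøl): the magnesium phenoxide delivers formaldehyde to the ortho carbon and a second formaldehyde oxidises the carbinol by hydride transfer. Only one ortho position is free, so the formyl group must enter between the hydroxyl and the benzyloxy group.

Step 6
Reactants: 8 3-(benzyloxy)-4-methoxybenzaldehyde
Product: 10 3-(benzyloxy)-4-methoxyphenol, via aryl formate 9 (not isolated)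
Conditions: mCPBA, CH2Cl2, 0 °C to rt; then K2CO3 (cat.), MeOH, rt
Reagents that add atoms: meta-chloroperoxybenzoic acid (mCPBA), OOC(=O)c1cccc(Cl)c1
Why: Baeyer–Villiger oxidation with aryl migration favoured by the para methoxy group, then methanolysis of formate 9; this gives the 1,2,4-trioxygenated pattern of ring B with the methyl ether already in place.

Step 7
Reactants: 10 3-(benzyloxy)-4-methoxyphenol
Product: 11 2,4-bis(benzyloxy)-1-methoxybenzene
Conditions: BnBr, K2CO3, DMF, rt
Reagents that add atoms: benzyl bromide, BrCc1ccccc1
Why: Williamson ether synthesis; both future phenols of ring B now carry the same hydrogenolysable group.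

Step 8
Reactants: 11 2,4-bis(benzyloxy)-1-methoxybenzene
Product: 12 ethyl 2-[2,4-bis(benzyloxy)-5-methoxyphenyl]-2-hydroxyacetate (racemic)
Conditions: ethyl glyoxylate (freshly depolymerised, excess), Yb(OTf)3 (10 mol%), CH2Cl2, rt
Reagents that add atoms: ethyl glyoxylate, CCOC(=O)C=O
Why: Friedel–Crafts hydroxyalkylation of an electron-rich arene with a glyoxylate; attack should occur at C5 of 11, which is para to one benzyloxy group and ortho to the other, while C3 is flanked by two ethers and C6 is meta to both. The mild lanthanide triflate should spare the benzyl ethers, and excess aldehyde limits a second arylation; the new stereocentre is formed racemic.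

Step 9
Reactants: 7 6-(benzyloxy)-2-hydroxy-3,4-dimethoxybenzaldehyde; 12 ethyl 2-[2,4-bis(benzyloxy)-5-methoxyphenyl]-2-hydroxyacetate
Product: 13 ethyl 2-[2,4-bis(benzyloxy)-5-methoxyphenyl]-2-[3-(benzyloxy)-2-formyl-5,6-dimethoxyphenoxy]acetate (racemic)
Conditions: PPh3, DIAD, THF, 0 °C to rt
Reagents that add atoms: none
Why: Mitsunobu etherification of an acidic salicylaldehyde-type phenol with a mandelate; the alkoxyphosphonium of 12 is displaced by the phenoxide to form the O1–C2 bond. The medium is near neutral, so the acidic C2–H of 13 is not enolised and aldol closure onto the ortho formyl group is avoided.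

Step 10
Reactants: 13 ethyl 2-[2,4-bis(benzyloxy)-5-methoxyphenyl]-2-[3-(benzyloxy)-2-formyl-5,6-dimethoxyphenoxy]acetate
Product: 14 2-[2,4-bis(benzyloxy)-5-methoxyphenyl]-2-[3-(benzyloxy)-2-(hydroxymethyl)-5,6-dimethoxyphenoxy]ethan-1-ol (racemic)
Conditions: LiAlH4, THF, 0 °C; Fieser work-up
Reagents that add atoms: none
Why: Hydride reduction of the ester and of the aryl aldehyde to the two primary alcohols; aryl ethers and the benzylic aryl ether at C2 are inert to LiAlH4.

Step 11
Reactants: 14 2-[2,4-bis(benzyloxy)-5-methoxyphenyl]-2-[3-(benzyloxy)-2-(hydroxymethyl)-5,6-dimethoxyphenoxy]ethan-1-ol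
Product: 15 6-(benzyloxy)-2-{1-[2,4-bis(benzyloxy)-5-methoxyphenyl]-2-oxoethoxy}-3,4-dimethoxybenzaldehyde (racemic)
Conditions: Dess–Martin periodinane (2.6 equiv), NaHCO3, CH2Cl2, 0 °C to rt; crude product used at once
Reagents that add atoms: none
Why: Dess–Martin oxidation of both primary alcohols to aldehydes without over-oxidation; the buffered, amine-free medium avoids enolisation of the C2–H and the five-membered aldol closure that a Swern base could trigger.

Step 12
Reactants: 15 6-(benzyloxy)-2-{1-[2,4-bis(benzyloxy)-5-methoxyphenyl]-2-oxoethoxy}-3,4-dimethoxybenzaldehyde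
Product: 16 5-(benzyloxy)-2-[2,4-bis(benzyloxy)-5-methoxyphenyl]-7,8-dimethoxychromane-3,4-diol (racemic, mixture of diastereomers)
Conditions: SmI2 (2.5 equiv), THF, −78 °C, slow addition of 15 at high dilution, no HMPA; aq. NH4Cl
Reagents that add atoms: none
Why: SmI2 should transfer the first electron to the aryl aldehyde, whose ketyl is benzylic and whose carbonyl can chelate samarium together with the ortho benzyloxy oxygen; this C4 ketyl attacks the samarium-bound C3 aldehyde carbon, and a second SmI2 reduces the resulting oxygen radical to the diolate of trivalent samarium. The closest known reaction type is the SmI2-mediated intramolecular pinacol coupling of dialdehydes to cyclic 1,2-diols. Ring C closes in the 6-exo mode: C4 attacks, the chain runs through C4a, C8a, O1 and C2, and the C3=O bond lies outside the new ring. The new stereocentres C3 and C4 form relative to the racemic C2 centre; chelation of both oxygens to samarium should favour the 3,4-cis diol with the C2 aryl group pseudo-equatorial, but no control is needed because step 13 removes all three centres. The selectivity that matters is chemoselectivity, since a ketyl at C3 could expel the ring A aryloxide from C2. This is countered by low temperature, the absence of HMPA, the faster electron transfer to the aryl aldehyde and fast intramolecular capture. Slow addition to excess SmI2 at high dilution holds back intermolecular coupling, and benzyl and methyl aryl ethers are inert under these conditions.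

Step 13
Reactants: 16 5-(benzyloxy)-2-[2,4-bis(benzyloxy)-5-methoxyphenyl]-7,8-dimethoxychromane-3,4-diol
Product: 18 5-(benzyloxy)-2-[2,4-bis(benzyloxy)-5-methoxyphenyl]-3-hydroxy-7,8-dimethoxy-4H-chromen-4-one, via 3,4-dione 17 (not isolated)
Conditions: DMSO, (CF3CO)2O, CH2Cl2, −78 °C; then Et3N, −78 °C to rt
Reagents that add atoms: none
Why: Swern-type oxidation with trifluoroacetic-anhydride-activated DMSO turns both carbinols into alkoxysulfonium salts before base is added, so no free alpha-hydroxy ketone is exposed to glycol cleavage. Et3N then gives dione 17, whose C2–H is alpha to the C3 ketone and enolises to the aromatic 3-hydroxy-4-pyranone 18, removing all three stereocentres.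

Step 14
Reactants: 18 5-(benzyloxy)-2-[2,4-bis(benzyloxy)-5-methoxyphenyl]-3-hydroxy-7,8-dimethoxy-4H-chromen-4-one
Product: 19 2-(2,4-dihydroxy-5-methoxyphenyl)-3,5-dihydroxy-7,8-dimethoxy-4H-chromen-4-one
Conditions: H2 (1 atm), Pd/C (10 wt%), EtOAc–MeOH, rt, exclusion of air on work-up
Reagents that add atoms: none
Why: Catalytic hydrogenolysis of the three benzyl aryl ethers; methyl ethers, the C2=C3 bond of the pyranone and the C4 carbonyl should not be reduced under these mild conditions, and the polyphenol is released in neutral, oxygen-free medium.

## Compound list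

1 | 3-hydroxy-4,5-dimethoxybenzaldehyde | COc1cc(C=O)cc(O)c1OC | starting material
2 | 3,4-dimethoxy-5-(methoxymethoxy)benzaldehyde | COCOc1cc(C=O)cc(OC)c1OC | intermediate
3 | 3,4-dimethoxy-5-(methoxymethoxy)phenyl formate (not isolated) | COCOc1cc(OC=O)cc(OC)c1OC | intermediate
4 | 3,4-dimethoxy-5-(methoxymethoxy)phenol | COCOc1cc(O)cc(OC)c1OC | intermediate
5 | 5-(benzyloxy)-1,2-dimethoxy-3-(methoxymethoxy)benzene | COCOc1cc(OCc2ccccc2)cc(OC)c1OC | intermediate
6 | 5-(benzyloxy)-2,3-dimethoxyphenol | COc1cc(OCc2ccccc2)cc(O)c1OC | intermediate
7 | 6-(benzyloxy)-2-hydroxy-3,4-dimethoxybenzaldehyde | COc1cc(OCc2ccccc2)c(C=O)c(O)c1OC | intermediate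
8 | 3-(benzyloxy)-4-methoxybenzaldehyde | COc1ccc(C=O)cc1OCc1ccccc1 | starting material
9 | 3-(benzyloxy)-4-methoxyphenyl formate (not isolated) | COc1ccc(OC=O)cc1OCc1ccccc1 | intermediate
10 | 3-(benzyloxy)-4-methoxyphenol | COc1ccc(O)cc1OCc1ccccc1 | intermediate
11 | 2,4-bis(benzyloxy)-1-methoxybenzene | COc1ccc(OCc2ccccc2)cc1OCc1ccccc1 | intermediate
12 | ethyl 2-[2,4-bis(benzyloxy)-5-methoxyphenyl]-2-hydroxyacetate (racemic) | CCOC(=O)C(O)c1cc(OC)c(OCc2ccccc2)cc1OCc1ccccc1 | intermediate
13 | ethyl 2-[2,4-bis(benzyloxy)-5-methoxyphenyl]-2-[3-(benzyloxy)-2-formyl-5,6-dimethoxyphenoxy]acetate (racemic) | CCOC(=O)C(Oc1c(OC)c(OC)cc(OCc2ccccc2)c1C=O)c1cc(OC)c(OCc2ccccc2)cc1OCc1ccccc1 | intermediate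
14 | 2-[2,4-bis(benzyloxy)-5-methoxyphenyl]-2-[3-(benzyloxy)-2-(hydroxymethyl)-5,6-dimethoxyphenoxy]ethan-1-ol (racemic) | OCC(Oc1c(OC)c(OC)cc(OCc2ccccc2)c1CO)c1cc(OC)c(OCc2ccccc2)cc1OCc1ccccc1 | intermediate
15 | 6-(benzyloxy)-2-{1-[2,4-bis(benzyloxy)-5-methoxyphenyl]-2-oxoethoxy}-3,4-dimethoxybenzaldehyde (racemic) | O=CC(Oc1c(OC)c(OC)cc(OCc2ccccc2)c1C=O)c1cc(OC)c(OCc2ccccc2)cc1OCc1ccccc1 | intermediate
16 | 5-(benzyloxy)-2-[2,4-bis(benzyloxy)-5-methoxyphenyl]-7,8-dimethoxychromane-3,4-diol (racemic, mixture of diastereomers) | COc1cc(OCc2ccccc2)c2c(c1OC)OC(c1cc(OC)c(OCc3ccccc3)cc1OCc1ccccc1)C(O)C2O | intermediate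
17 | 5-(benzyloxy)-2-[2,4-bis(benzyloxy)-5-methoxyphenyl]-7,8-dimethoxychromane-3,4-dione (racemic, not isolated) | COc1cc(OCc2ccccc2)c2c(c1OC)OC(c1cc(OC)c(OCc3ccccc3)cc1OCc1ccccc1)C(=O)C2=O | intermediate
18 | 5-(benzyloxy)-2-[2,4-bis(benzyloxy)-5-methoxyphenyl]-3-hydroxy-7,8-dimethoxy-4H-chromen-4-one | COc1cc(OCc2ccccc2)c2c(=O)c(O)c(-c3cc(OC)c(OCc4ccccc4)cc3OCc3ccccc3)oc2c1OC | intermediate
19 | 2-(2,4-dihydroxy-5-methoxyphenyl)-3,5-dihydroxy-7,8-dimethoxy-4H-chromen-4-one | COc1cc(-c2oc3c(OC)c(OC)cc(O)c3c(=O)c2O)c(O)cc1O | target

## Step count and least certain steps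

Total step count: 14. Longest linear sequence: 11 steps (steps 1 to 5, then 9 to 14); the ring B branch (steps 6 to 8) joins at step 9.

**Step 12 (key step).** The most likely failure is electron transfer to the alpha-aryloxy aldehyde followed by expulsion of the ring A phenoxide, that is, reductive cleavage of the C2–O1 bond. Plain reduction of either aldehyde to the alcohol and intermolecular coupling are the other risks. The alpha oxygen and chelation make the aliphatic aldehyde a better acceptor than a simple alkanal, so the margin over the aryl aldehyde is narrower than usual.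

The fallback sets out from 7 and 11 and makes the C3–C4 bond at the alkene level without any reducing metal:
- Vilsmeier–Haack formylation of 11 (POCl3, DMF) should give 2,4-bis(benzyloxy)-5-methoxybenzaldehyde F1.
- Ohira–Bestmann homologation (K2CO3, MeOH) gives 1,5-bis(benzyloxy)-2-ethynyl-4-methoxybenzene F2.
- Hydroboration with catecholborane and hydrolysis gives (E)-{2-[2,4-bis(benzyloxy)-5-methoxyphenyl]ethenyl}boronic acid F3.
- Heating 7 with F3 and dibenzylamine in dioxane should give 5-(benzyloxy)-2-[2,4-bis(benzyloxy)-5-methoxyphenyl]-7,8-dimethoxy-2H-chromene F4. The sequence is Petasis-type alkenyl transfer to the iminium ion (forming C3–C4), loss of the amine to an ortho-quinone methide, and 6π-electrocyclisation (forming O1–C2).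
- Upjohn dihydroxylation of the C3=C4 bond (OsO4 cat., N-methylmorpholine N-oxide, acetone–water) gives the 3,4-cis diol anti to the C2 aryl group. This is one diastereomer of 16, where the route is rejoined. Compounds 13, 14 and 15 are bypassed.

**Step 11.** The risk is loss of the alpha-aryl-alpha-aryloxy aldehyde during its formation and isolation: enolisation at C2 with aldol addition to the neighbouring aryl aldehyde, hydrate formation, or air oxidation. The fallback sets out from 13 and replaces steps 10 and 11, so 15 is never formed under oxidising conditions.
- Acetalisation of the aryl aldehyde (HC(OEt)3, EtOH, pyridinium tosylate) gives ethyl 2-[2,4-bis(benzyloxy)-5-methoxyphenyl]-2-[3-(benzyloxy)-2-(diethoxymethyl)-5,6-dimethoxyphenoxy]acetate F5.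
- Partial reduction of the ester with i-Bu2AlH at −78 °C gives 2-[2,4-bis(benzyloxy)-5-methoxyphenyl]-2-[3-(benzyloxy)-2-(diethoxymethyl)-5,6-dimethoxyphenoxy]acetaldehyde F6. The alpha oxygen stabilises the tetrahedral aluminium hemiacetal.
- The electron-rich benzaldehyde acetal is very acid-labile and is opened with pyridinium tosylate in wet acetone just before step 12, returning to the route at 15.

**Step 8.** The risk is a second Friedel–Crafts alkylation of 11 by the product, through ionisation of the doubly activated benzylic alcohol, leading to diarylacetate formation. Slow Lewis-acid debenzylation is a lesser risk. The fallback sets out from 11.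
- Bromination with N-bromosuccinimide in MeCN gives 1,5-bis(benzyloxy)-2-bromo-4-methoxybenzene F7.
- Bromine–lithium exchange (n-BuLi, THF, −78 °C) and quenching with diethyl oxalate give ethyl 2-[2,4-bis(benzyloxy)-5-methoxyphenyl]-2-oxoacetate F8.
- NaBH4 in EtOH at −20 °C reduces only the ketone and returns to the route at 12.

**Step 9.** The risk is slow etherification, because the phenol of 7 has two ortho substituents and is hydrogen-bonded to the formyl group. N-alkylation of the reduced azodicarboxylate by the easily ionised mandelate is the competing process. The fallback sets out from 12.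
- PBr3 in CH2Cl2 at 0 °C gives ethyl 2-[2,4-bis(benzyloxy)-5-methoxyphenyl]-2-bromoacetate F9.
- F9 alkylates the potassium phenoxide of 7 (K2CO3, acetone, rt) and returns to the route at 13. The reaction is kept short and at room temperature so that the C2–H of 13 is not enolised.

**Step 13.** The risks are cleavage of the C3–C4 bond, a stalled second oxidation, or methylthiomethyl ether formation at the new enol. The fallback sets out from 16.
- MnO2 in CH2Cl2 oxidises only the benzylic C4 carbinol and gives 5-(benzyloxy)-2-[2,4-bis(benzyloxy)-5-methoxyphenyl]-3-hydroxy-7,8-dimethoxychroman-4-one F10.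
- Cu(OAc)2 with NH4NO3 in aqueous acetic acid (the benzoin-to-benzil oxidation, with divalent copper as oxidant) takes the alpha-hydroxy ketone to the dione. This enolises and returns to the route at 18.

## Further compounds

F1 | step 12 | 2,4-bis(benzyloxy)-5-methoxybenzaldehyde | COc1cc(C=O)c(OCc2ccccc2)cc1OCc1ccccc1
F2 | step 12 | 1,5-bis(benzyloxy)-2-ethynyl-4-methoxybenzene | COc1cc(C#C)c(OCc2ccccc2)cc1OCc1ccccc1
F3 | step 12 | (E)-{2-[2,4-bis(benzyloxy)-5-methoxyphenyl]ethenyl}boronic acid | COc1cc(/C=C/B(O)O)c(OCc2ccccc2)cc1OCc1ccccc1
F4 | step 12 | 5-(benzyloxy)-2-[2,4-bis(benzyloxy)-5-methoxyphenyl]-7,8-dimethoxy-2H-chromene (racemic) | COc1cc(OCc2ccccc2)c3C=CC(Oc3c1OC)c1cc(OC)c(OCc2ccccc2)cc1OCc1ccccc1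
F5 | step 11 | ethyl 2-[2,4-bis(benzyloxy)-5-methoxyphenyl]-2-[3-(benzyloxy)-2-(diethoxymethyl)-5,6-dimethoxyphenoxy]acetate (racemic) | CCOC(=O)C(Oc1c(OC)c(OC)cc(OCc2ccccc2)c1C(OCC)OCC)c1cc(OC)c(OCc2ccccc2)cc1OCc1ccccc1
F6 | step 11 | 2-[2,4-bis(benzyloxy)-5-methoxyphenyl]-2-[3-(benzyloxy)-2-(diethoxymethyl)-5,6-dimethoxyphenoxy]acetaldehyde (racemic) | O=CC(Oc1c(OC)c(OC)cc(OCc2ccccc2)c1C(OCC)OCC)c1cc(OC)c(OCc2ccccc2)cc1OCc1ccccc1
F7 | step 8 | 1,5-bis(benzyloxy)-2-bromo-4-methoxybenzene | COc1cc(Br)c(OCc2ccccc2)cc1OCc1ccccc1
F8 | step 8 | ethyl 2-[2,4-bis(benzyloxy)-5-methoxyphenyl]-2-oxoacetate | CCOC(=O)C(=O)c1cc(OC)c(OCc2ccccc2)cc1OCc1ccccc1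
F9 | step 9 | ethyl 2-[2,4-bis(benzyloxy)-5-methoxyphenyl]-2-bromoacetate (racemic) | CCOC(=O)C(Br)c1cc(OC)c(OCc2ccccc2)cc1OCc1ccccc1
F10 | step 13 | 5-(benzyloxy)-2-[2,4-bis(benzyloxy)-5-methoxyphenyl]-3-hydroxy-7,8-dimethoxychroman-4-one (racemic, mixture of diastereomers) | COc1cc(OCc2ccccc2)c2c(c1OC)OC(c1cc(OC)c(OCc3ccccc3)cc1OCc1ccccc1)C(O)C2=O
A1 | alternative 1 | 2-[2,4-bis(benzyloxy)-5-methoxyphenyl]-5,8-dihydroxy-7-methoxy-4-oxo-4H-chromen-3-yl acetate | COc1cc(O)c2c(=O)c(OC(C)=O)c(-c3cc(OC)c(OCc4ccccc4)cc3OCc3ccccc3)oc2c1O
A2 | alternative 1 | 1-[2,4-bis(benzyloxy)-5-methoxyphenyl]-3-(2,5-dihydroxy-4-methoxyphenyl)-1,3-dioxopropan-2-yl acetate (racemic) | COc1cc(O)c(cc1O)C(=O)C(OC(C)=O)C(=O)c1cc(OC)c(OCc2ccccc2)cc1OCc1ccccc1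
A3 | alternative 1 | 1-[2,4-bis(benzyloxy)-5-methoxyphenyl]-3-(4-methoxy-3,6-dioxocyclohexa-1,4-dien-1-yl)-1,3-dioxopropan-2-yl acetate (racemic) | COC1=CC(=O)C(=CC1=O)C(=O)C(OC(C)=O)C(=O)c1cc(OC)c(OCc2ccccc2)cc1OCc1ccccc1
A4 | alternative 2 | 5-(benzyloxy)-2-[2,4-bis(benzyloxy)-5-methoxyphenyl]-7,8-dimethoxy-4H-chromen-4-one | COc1cc(OCc2ccccc2)c2c(=O)cc(-c3cc(OC)c(OCc4ccccc4)cc3OCc3ccccc3)oc2c1OC
A5 | alternative 2 | 3-(benzyloxy)-2-iodo-5,6-dimethoxyphenol | COc1cc(OCc2ccccc2)c(I)c(O)c1OC
A6 | alternative 2 | 1,5-bis(benzyloxy)-2-ethynyl-4-methoxybenzene | C#Cc1cc(OC)c(OCc2ccccc2)cc1OCc1ccccc1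
A7 | alternative 3 | 3-(benzyloxy)-2-(2,4-dihydroxy-5-methoxyphenyl)-5,7,8-trimethoxy-4H-chromen-4-one | COc1cc(-c2oc3c(OC)c(OC)cc(OC)c3c(=O)c2OCc2ccccc2)c(O)cc1O
A8 | alternative 3 | 3-(benzyloxy)-2-ethynyl-5,7,8-trimethoxy-4H-chromen-4-one | C#Cc1oc2c(OC)c(OC)cc(OC)c2c(=O)c1OCc1ccccc1
A9 | alternative 3 | 1,4-dimethoxy-1,3-bis[(trimethylsilyl)oxy]buta-1,3-diene (double-bond geometry not defined) | COC=C(O[Si](C)(C)C)C=C(OC)O[Si](C)(C)C
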